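The amounts counted by substrate add up to the charge, 100 % in the last dawn reading. So what substrate loses stands in the other columns, and we need two things: how fast substrate falls, and how its loss divides.

all flasks: gas phase 23 mM (held)
- autumn: substrate 0.037 M; temperature −15 °C; run made earlier
- dawn: substrate 0.15 M; temperature 5 °C; run made earlier
- blue: substrate 0.075 M; temperature 0 °C; time 40 h
- violet: substrate 0.075 M; temperature 10 °C; time 40 h

| run | time / h | substrate / % | target / % | over-reaction product / % | over-reacted product / % |
|---|---|---|---|---|---|
| autumn | 6.00 | 98.8 | 0.8 | 0 | 0 |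
| autumn | 15.0 | 96.5 | 3.4 | 0 | 0 |
| autumn | 30.0 | 91.8 | 8.4 | 0 | 0.2 |
| autumn | 48.0 | 86.5 | 13.2 | 0.4 | 0 |
| dawn | 6.00 | 94.1 | 6.8 | 0.7 | 0.6 |
| dawn | 12.0 | 85.5 | 12.7 | 1.2 | 0.3 |
| dawn | 20.0 | 76.5 | 20.8 | 3.3 | 0.2 |
| dawn | 25.0 | 71.0 | 24.1 | 4.8 | 0.3 |

(scatter of a reading: 0.3 percentage points)

- which of these there is most of at the end, counted by the substrate in it, blue (substrate / over-reacted product / over-reaction product / target)
- which of these there is most of at the end, counted by the substrate in it, violet (substrate / over-reacted product / over-reaction product / target)
- the largest of these amounts at the end, in percent of the substrate charged, blue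
- the largest of these amounts at the end, in percent of the substrate charged, violet

- at the start none of the gas is dissolved
- the earlier runs were read with a standard deviation of 0.3 percentage points
- reactions considered so far: gas phase <-> dissolved gas; substrate + dissolved gas <-> target; dissolved gas + target -> over-reacted product; dissolved gas + target -> over-reaction product

Take the last row of each table and replace the substrate curve by its mean, a single first-order decay. The autumn run gives 0.00302 h⁻¹ at −15 °C, the dawn run 0.0137 h⁻¹ at 5 °C. This logarithm of charged over left, divided by the elapsed time, is our mean loss constant, a pseudo-first-order constant. The runs differ in charge too, but we lay the change on temperature and draw the logarithm of the constant straight against it. By our own reckoning blue gets 0.00939 h⁻¹ and violet 0.0200 h⁻¹, so after 40 h substrate stands at 68.7 % and 44.9 %.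

The first dawn row shows the error of the mean. Over 6.00 h it gives 0.0101 h⁻¹, slower than over 25.0 h. The curve steepens, so our substrate values lean high.

Blue stays above half and substrate leads there. In violet, target would need 81.7 % of what substrate lost to pass it. In the dawn run that share fell from 88.5 % to 83.1 %, and violet runs hotter and longer. So we put substrate first in violet.

The forecast, with figures of its own, says substrate at 68 % in blue and substrate at 46 % in violet: “Substrate still leads”.

The flask gives substrate at 63.6 % in blue and substrate at 41.7 % in violet, with target at 29.6 % there.

    gas phase ⇌ dissolved gas, rate k1*(csat - [dissolved gas]) (kL = 0.00523 min⁻¹)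
    substrate + dissolved gas ⇌ target (K = 138 L mol⁻¹, k = 0.0110 L mol⁻¹ min⁻¹, Ea = 60.0 kJ mol⁻¹, ΔH = −11.0 kJ mol⁻¹)
    dissolved gas + target → over-reacted product (k = 7.21 × 10⁻⁴ L mol⁻¹ min⁻¹, Ea = 71.0 kJ mol⁻¹)
    dissolved gas + target → over-reaction product (k = 0.00885 L mol⁻¹ min⁻¹, Ea = 76.0 kJ mol⁻¹)
    (constants at 0 °C)

The forecast held. Blue's mean constant comes to 0.0113 h⁻¹, faster than our 0.00939 h⁻¹, the leaning the dawn rows showed. The gap between the flasks comes from the difference in temperature: violet at blue's temperature holds 63.6 % substrate, not 41.7 %. In a neighbour flask, a repeat of blue at 25 °C, the same line gives 0.0621 h⁻¹, hence 8.34 % substrate. The flask holds 15.7 %, and over-reaction product leads at 70.2 %.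

The numbers in the tables are calculated with made-up constants, noise included.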